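The meeting opened on the grey run. The chair laid out the flasks, the readings and the questions.

in all of them: free catalyst 0.0480 M

| charge | starting material | partner | time |
|---|---|---|---|
| amber | 0.600 M | 0.720 M |  |
| blue | 0.360 M | 0.480 M |  |
| teal | 1.20 M | 0.720 M |  |
| grey | 2.10 M | 0.720 M | 170 s |

- amber run (time / s: [product] / M): 28: 0.047; 57: 0.098; 85: 0.151; 110: 0.190; 140: 0.235; 170: 0.267
- blue run (time / s: [product] / M): 28: 0.026; 57: 0.069; 85: 0.097; 110: 0.127; 140: 0.158; 170: 0.180
- teal run (time / s: [product] / M): 28: 0.065; 57: 0.144; 85: 0.210; 110: 0.269; 140: 0.335; 170: 0.404

(scatter of a reading: 0.003 M)

- Overall: starting material + partner -> product, with free catalyst as catalyst.
- Constant volume, constant temperature.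
- A reading of a species includes what of it is bound.
- An order is taken over about fifteen percent of the charge, up and down.

- apparent order in [starting material] of the starting rate, round the charge of the amber run (the rate where two percent of its starting material have turned into product) (one fixed amount of product, the same in the runs compared)
- apparent order in [partner] of the starting rate, round the charge of the amber run (the rate where two percent of its starting material have turned into product)
- the blue run starts with 0.240 M less of starting material and of partner than the amber run, and with no product. Compared where both hold the same amount of starting material, once fifteen percent of what the blue run was charged with has turned into product, is the blue run faster, slower or alike (within a tenth)?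
- product in the grey run at 170 s, as a share of the starting material charged

The first chemist argued that one constant carries the case. At 85 s the teal run, charged with twice the starting material of the amber run at equal partner, had made 1.39 times the product of the amber run. She read that ratio, with its scatter, through a saturation law and got 0.770 M for the apparent Michaelis constant, the holding of starting material at which the rate, partner fixed, stands at 0.5 of its ceiling.

The apparent order in starting material is then that constant over the constant plus the holding, so she put it at 0.562 round the amber charge. For the grey run she scaled the teal product at 170 s. Taking the charge less half the teal product at that time as the mean holding, she estimated 0.998 M for the teal run and 1.90 M for the grey run. That gave 0.509 M of product, or 24.2% of the charge.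

A colleague wrote the balance of partner, bound forms counted, the limiting reagent of the grey run, which allows 34.3% of the starting material. Her figure stands below that cap, but it leaves 0.211 M of partner, less than the 0.316 M left in the teal run at 170 s. He therefore minuted her figure as possibly high.

The forecast, made separately, gave an order in starting material of 0.57 (0.42 to 0.72), an order in partner of 0.05 (−0.08 to 0.22), alike for the comparison of the blue and amber runs, and 23.3% (20.5% to 26%) for the grey run, a share that differs from the first chemist's. On partner it said: “Teal stays almost straight even as partner falls from 0.72 to about 0.32 M, so partner barely matters.”

The flask gave 0.54 in starting material and 0.11 in partner, against the forecast's 0.05. The blue run came out alike, at a rate ratio of 1.0, and the grey run reached 23.3%.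

    free catalyst + starting material → catalyst-substrate complex (0.1240 M⁻¹ s⁻¹)
    catalyst-substrate complex + partner → loaded catalyst (1.540 M⁻¹ s⁻¹)
    loaded catalyst → product + free catalyst (0.5920 s⁻¹)
    free catalyst + starting material ⇌ idle catalyst-substrate complex, settled at all times (0.7680 M⁻¹)
    2 partner ⇌ idle reagent dimer, settled at all times (4.790 M⁻¹)

In the grey run at 170 s, tying up free catalyst with starting material as idle catalyst-substrate complex costs 8.8 percentage points of product. The constant carries to the grey run without the tying up. The order in starting material without it is 0.68 at the amber charge, which gives an apparent Michaelis constant of 1.30 M. Scaling 23.3% by each constant over itself plus 1.90 M, on the assumption that the tying up leaves the rate at vanishing holding of starting material unchanged, gives about 32.8%, and the grey run without the tying up gave 32.1%.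

The numbers in the tables are calculated on assumed constants; noise was put on by code.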